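**Retrosynthetic overview**

1. The target is robinetinidol-(4β→8)-epigallocatechin: upper unit (2R,3S,4R), 2,3-trans-3,4-cis; lower unit (2R,3R). The last disconnections are the ten benzyl ethers and then the C3 carbinol of the upper unit, back to a flavan-3-one whose C2 and C4 epimerise, so that one dynamic kinetic reduction sets C2, C3 and C4 together.
2. Key disconnection: ring C of the upper unit (O1, C2, C3, C4, C4a, C8a) comes from the five-membered ring of a 2-arylbenzofuran-3(2H)-one (O1, C2, C3 and the two ring A carbons) by inserting C4 between the carbonyl carbon C3 and the ring A carbon. C4 arrives as the carbon of an aryldiazomethane that already carries C8' of ring D, so one ring expansion joins the two flavan halves and makes C3–C4 and C4–C4a.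
3. Feature that allows it: C3 is the oxygen-bearing carbon between C2 and C4 and can stand as a ketone; the ring A carbon C4a is para to the C7 oxygen and ortho to O1, with no oxygen at C5, so it is an electron-rich migrating aryl terminus; C4 carries only H and the bond to C8'.
4. Fragments: the lower unit with both stereocenters comes from (−)-epigallocatechin (benzylation, C8 bromide, aldehyde, hydrazone); the furanone comes from 3-(benzyloxy)phenol, 3,4,5-tris(benzyloxy)benzaldehyde and bromoform.
5. Ring order: rings A and B of the upper unit and all rings of the lower unit come with the starting materials; the furanone ring is closed in step 7 and expanded to ring C in step 8.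

Key step: step 8

Remark: the carbon α to the ketone in the furanone (C2) and the two carbons α to the ketone in the ring-expanded flavan-3-one (C2, C4) epimerise by enolisation; these compounds are written without configuration at those centers, which are fixed only in step 9.

**Route**

Step 1
Reactants: 1 (−)-epigallocatechin, (2R,3R)-2-(3,4,5-trihydroxyphenyl)chromane-3,5,7-triol
Product: 2 (2R,3R)-5,7-bis(benzyloxy)-2-[3,4,5-tris(benzyloxy)phenyl]chroman-3-ol (penta-O-benzyl-epigallocatechin)
Conditions: BnBr, K2CO3, DMF, 0 °C → rt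
Reagents that add atoms: benzyl bromide, BrCc1ccccc1
Why: Williamson etherification of the five phenoxides; K2CO3 does not deprotonate the secondary C3 alcohol, and no stereocenter is touched.

Step 2
Reactants: 2 (2R,3R)-5,7-bis(benzyloxy)-2-[3,4,5-tris(benzyloxy)phenyl]chroman-3-ol
Product: 3 (2R,3R)-3,5,7-tris(benzyloxy)-2-[3,4,5-tris(benzyloxy)phenyl]chromane (hexa-O-benzyl-epigallocatechin)
Conditions: NaH, BnBr, cat. Bu4NI, DMF, 0 °C → rt
Reagents that add atoms: benzyl bromide, BrCc1ccccc1
Why: Williamson etherification of the secondary alkoxide, which removes the last acidic proton before the organolithium step; C2 and C3 are unaffected.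

Step 3
Reactants: 3 (2R,3R)-3,5,7-tris(benzyloxy)-2-[3,4,5-tris(benzyloxy)phenyl]chromane
Product: 4 (2R,3R)-3,5,7-tris(benzyloxy)-8-bromo-2-[3,4,5-tris(benzyloxy)phenyl]chromane
Conditions: NBS (1.0 equiv), CH2Cl2, −78 → 0 °C
Reagents that add atoms: N-bromosuccinimide, O=C1CCC(=O)N1Br
Why: Electrophilic aromatic bromination of the phloroglucinol-type ring, where C8 (between the C7 ether and the ring oxygen) is the position that reacts first in benzylated flavan-3-ols.

Step 4
Reactants: 4 (2R,3R)-3,5,7-tris(benzyloxy)-8-bromo-2-[3,4,5-tris(benzyloxy)phenyl]chromane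
Product: 6 (2R,3R)-3,5,7-tris(benzyloxy)-2-[3,4,5-tris(benzyloxy)phenyl]chromane-8-carbaldehyde, via 8-lithio arene 5 (not isolated)
Conditions: nBuLi, THF, −78 °C; DMF, −78 °C → rt; aq. NH4Cl
Reagents that add atoms: N,N-dimethylformamide, CN(C)C=O
Why: Bromine–lithium exchange followed by formylation of the aryllithium with DMF (Bouveault-type); exchange at −78 °C is faster than any benzylic deprotonation.

Step 5
Reactants: 6 (2R,3R)-3,5,7-tris(benzyloxy)-2-[3,4,5-tris(benzyloxy)phenyl]chromane-8-carbaldehyde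
Product: 7 (E)-hydrazone of 6, (2R,3R)-3,5,7-tris(benzyloxy)-8-(hydrazinylidenemethyl)-2-[3,4,5-tris(benzyloxy)phenyl]chromane
Conditions: N2H4·H2O (excess), EtOH/THF, 60 °C
Reagents that add atoms: hydrazine (as hydrate), NN
Why: Hydrazone formation by condensation; the large excess of hydrazine suppresses azine formation.

Step 6
Reactants: 8 3-(benzyloxy)phenol; 9 3,4,5-tris(benzyloxy)benzaldehyde
Product: 10 rac-2-[3-(benzyloxy)phenoxy]-2-[3,4,5-tris(benzyloxy)phenyl]acetic acid
Conditions: CHBr3, KOH, LiCl, 1,4-dioxane/H2O, 0 °C → rt; then aq. HCl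
Reagents that add atoms: bromoform, BrC(Br)Br; potassium hydroxide, [K+].[OH-]
Why: Jocic–Reeve reaction: tribromomethanide adds to the aldehyde, the gem-dibromoepoxide is opened at the benzylic carbon by the phenoxide of 8, and the acyl bromide is hydrolysed; the new stereocenter is racemic and becomes the labile furanone C2.

Step 7
Reactants: 10 rac-2-[3-(benzyloxy)phenoxy]-2-[3,4,5-tris(benzyloxy)phenyl]acetic acid
Product: 12 rac-6-(benzyloxy)-2-[3,4,5-tris(benzyloxy)phenyl]benzofuran-3(2H)-one, via mixed trifluoroacetic anhydride 11 (not isolated)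
Conditions: TFAA, CH2Cl2, 0 °C → rt, Ar
Reagents that add atoms: none
Why: Intramolecular Friedel–Crafts acylation through the mixed anhydride (5-exo closure of the furanone ring) at the position para to the benzyloxy group and ortho to the ether oxygen, without a free acylium ion and without Lewis acids that attack benzyl ethers.

Step 8
Reactants: 7 (E)-hydrazone of the lower-unit 8-carbaldehyde; 12 rac-6-(benzyloxy)-2-[3,4,5-tris(benzyloxy)phenyl]benzofuran-3(2H)-one
Product: 14 7-(benzyloxy)-2-[3,4,5-tris(benzyloxy)phenyl]-4-{(2R,3R)-3,5,7-tris(benzyloxy)-2-[3,4,5-tris(benzyloxy)phenyl]chroman-8-yl}chroman-3-one (C2/C4 epimer mixture), via aryldiazomethane 13 (not isolated)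
Conditions: 7, MnO2, MgSO4, CH2Cl2, 0 °C, filtration under Ar; the filtrate added to 12 (1.5 equiv), Sc(OTf)3 (10 mol %), toluene/CH2Cl2, −78 → −30 °C
Reagents that add atoms: none
Why: The nucleophilic diazo carbon of 13 adds to the Sc(OTf)3-activated C3 carbonyl of the five-membered ketone 12, and the β-oxido diazonium ion loses N2 with 1,2-shift of the ring A carbon from C3 to the diazo carbon, which thereby becomes C4 between the carbonyl and ring A. The closest known reaction type is the Tiffeneau–Demjanov-type (Büchner–Curtius–Schlotterbeck) homologation of cyclic ketones with aryldiazomethanes under Sc(OTf)3 catalysis, together with the aryl-migrating diazoalkane homologations of aryl ketones and of isatins. No ring is closed by cyclisation: the pyran ring arises from the furanone ring by one-carbon ring expansion (1,2-aryl shift), and the interflavan bond C4–C8' comes in ready-made with the diazo carbon. The new stereocenter C4 is not controlled here: it and C2 are α to the ketone and equilibrate, and both are fixed in step 9. The selectivity needed is migration of the aryl carbon and not of C2; the substrate secures it because the migrating ring A carbon is para to the benzyloxy group and ortho to O1 (phenonium-like transition state), whereas C2 is an oxygen-bearing, more hindered sp3 carbon. A spiro-epoxide formed by O-closure of the same intermediate should converge to 14 under the Lewis acid by opening at the carbon stabilised by ring D and the same aryl shift.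

Step 9
Reactants: 14 deca-O-benzyl flavan-3-one (C2/C4 epimer mixture)
Product: 15 (2R,3S,4R)-7-(benzyloxy)-2-[3,4,5-tris(benzyloxy)phenyl]-4-{(2R,3R)-3,5,7-tris(benzyloxy)-2-[3,4,5-tris(benzyloxy)phenyl]chroman-8-yl}chroman-3-ol
Conditions: RuCl(TsDPEN)(p-cymene) (5 mol %, enantiomer chosen for the configuration of 15), HCO2H (3 equiv), DBU (4 equiv), DMF, 40 °C, Ar
Reagents that add atoms: none
Why: Noyori–Ikariya transfer hydrogenation under dynamic kinetic resolution: C2 and C4 epimerise through the enols, the 2,4-trans ketone with ring D pseudo-axial at C4 and the C2 aryl group equatorial takes hydride at C3 axially on the face anti to ring D (giving 3-OH cis to the C4 aryl and trans to the C2 aryl), and the chosen enantiomer of the ligand, on the working model that the oxygen-bearing C2 flank occupies the site of the aryl group of simple aryl ketones, should select the (2R,4R) series and give 3S.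

Step 10
Reactants: 15 deca-O-benzyl-robinetinidol-(4β→8)-epigallocatechin
Product: 16 robinetinidol-(4β→8)-epigallocatechin, (2R,3S,4R)-2-(3,4,5-trihydroxyphenyl)-4-[(2R,3R)-3,5,7-trihydroxy-2-(3,4,5-trihydroxyphenyl)chroman-8-yl]chromane-3,7-diol
Conditions: H2 (1 atm), Pd(OH)2/C, THF/MeOH, rt
Reagents that add atoms: none
Why: Hydrogenolysis of the ten benzyl ethers; no stereocenter is affected, and the interflavan bond of a 5-deoxy upper unit is stable under neutral hydrogenation.

**Compound list**

1 | (−)-epigallocatechin | O[C@@H]1Cc2c(O)cc(O)cc2O[C@@H]1c1cc(O)c(O)c(O)c1 | starting material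
2 | (2R,3R)-5,7-bis(benzyloxy)-2-[3,4,5-tris(benzyloxy)phenyl]chroman-3-ol | O[C@@H]1Cc2c(OCc3ccccc3)cc(OCc3ccccc3)cc2O[C@@H]1c1cc(OCc2ccccc2)c(OCc2ccccc2)c(OCc2ccccc2)c1 | intermediate
3 | (2R,3R)-3,5,7-tris(benzyloxy)-2-[3,4,5-tris(benzyloxy)phenyl]chromane | c1ccccc1CO[C@@H]1Cc2c(OCc3ccccc3)cc(OCc3ccccc3)cc2O[C@@H]1c1cc(OCc2ccccc2)c(OCc2ccccc2)c(OCc2ccccc2)c1 | intermediate
4 | (2R,3R)-3,5,7-tris(benzyloxy)-8-bromo-2-[3,4,5-tris(benzyloxy)phenyl]chromane | c1ccccc1CO[C@@H]1Cc2c(OCc3ccccc3)cc(OCc3ccccc3)c(Br)c2O[C@@H]1c1cc(OCc2ccccc2)c(OCc2ccccc2)c(OCc2ccccc2)c1 | intermediate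
5 | (2R,3R)-3,5,7-tris(benzyloxy)-2-[3,4,5-tris(benzyloxy)phenyl]chroman-8-yllithium | c1ccccc1CO[C@@H]1Cc2c(OCc3ccccc3)cc(OCc3ccccc3)c([Li])c2O[C@@H]1c1cc(OCc2ccccc2)c(OCc2ccccc2)c(OCc2ccccc2)c1 | intermediate (not isolated)
6 | (2R,3R)-3,5,7-tris(benzyloxy)-2-[3,4,5-tris(benzyloxy)phenyl]chromane-8-carbaldehyde | c1ccccc1CO[C@@H]1Cc2c(OCc3ccccc3)cc(OCc3ccccc3)c(C=O)c2O[C@@H]1c1cc(OCc2ccccc2)c(OCc2ccccc2)c(OCc2ccccc2)c1 | intermediate
7 | (E)-hydrazone of 6 | c1ccccc1CO[C@@H]1Cc2c(OCc3ccccc3)cc(OCc3ccccc3)c(/C=N/N)c2O[C@@H]1c1cc(OCc2ccccc2)c(OCc2ccccc2)c(OCc2ccccc2)c1 | intermediate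
8 | 3-(benzyloxy)phenol | Oc1cccc(OCc2ccccc2)c1 | starting material
9 | 3,4,5-tris(benzyloxy)benzaldehyde | O=Cc1cc(OCc2ccccc2)c(OCc2ccccc2)c(OCc2ccccc2)c1 | starting material
10 | rac-2-[3-(benzyloxy)phenoxy]-2-[3,4,5-tris(benzyloxy)phenyl]acetic acid | OC(=O)C(Oc1cccc(OCc2ccccc2)c1)c1cc(OCc2ccccc2)c(OCc2ccccc2)c(OCc2ccccc2)c1 | intermediate
11 | mixed anhydride of 10 with trifluoroacetic acid | FC(F)(F)C(=O)OC(=O)C(Oc1cccc(OCc2ccccc2)c1)c1cc(OCc2ccccc2)c(OCc2ccccc2)c(OCc2ccccc2)c1 | intermediate (not isolated)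
12 | rac-6-(benzyloxy)-2-[3,4,5-tris(benzyloxy)phenyl]benzofuran-3(2H)-one (C2 labile) | O=C1C(c2cc(OCc3ccccc3)c(OCc3ccccc3)c(OCc3ccccc3)c2)Oc2cc(OCc3ccccc3)ccc12 | intermediate
13 | (2R,3R)-3,5,7-tris(benzyloxy)-8-(diazomethyl)-2-[3,4,5-tris(benzyloxy)phenyl]chromane | c1ccccc1CO[C@@H]1Cc2c(OCc3ccccc3)cc(OCc3ccccc3)c(C=[N+]=[N-])c2O[C@@H]1c1cc(OCc2ccccc2)c(OCc2ccccc2)c(OCc2ccccc2)c1 | intermediate (not isolated)
14 | 7-(benzyloxy)-2-[3,4,5-tris(benzyloxy)phenyl]-4-{(2R,3R)-3,5,7-tris(benzyloxy)-2-[3,4,5-tris(benzyloxy)phenyl]chroman-8-yl}chroman-3-one (C2 and C4 of the new ring labile, not specified) | c1ccccc1COc1ccc2c(c1)OC(c1cc(OCc3ccccc3)c(OCc3ccccc3)c(OCc3ccccc3)c1)C(=O)C2c1c(OCc3ccccc3)cc(OCc3ccccc3)c2c1O[C@H](c1cc(OCc3ccccc3)c(OCc3ccccc3)c(OCc3ccccc3)c1)[C@H](OCc1ccccc1)C2 | intermediate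
15 | (2R,3S,4R)-7-(benzyloxy)-2-[3,4,5-tris(benzyloxy)phenyl]-4-{(2R,3R)-3,5,7-tris(benzyloxy)-2-[3,4,5-tris(benzyloxy)phenyl]chroman-8-yl}chroman-3-ol | c1ccccc1COc1ccc2c(c1)O[C@H](c1cc(OCc3ccccc3)c(OCc3ccccc3)c(OCc3ccccc3)c1)[C@@H](O)[C@H]2c1c(OCc3ccccc3)cc(OCc3ccccc3)c2c1O[C@H](c1cc(OCc3ccccc3)c(OCc3ccccc3)c(OCc3ccccc3)c1)[C@H](OCc1ccccc1)C2 | intermediate
16 | robinetinidol-(4β→8)-epigallocatechin | Oc1ccc2c(c1)O[C@H](c1cc(O)c(O)c(O)c1)[C@@H](O)[C@H]2c1c(O)cc(O)c2c1O[C@H](c1cc(O)c(O)c(O)c1)[C@H](O)C2 | target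

**Step count and risks**

Total: 10 steps. Longest linear sequence: 8 steps (steps 1–5, 8, 9, 10). The three steps most likely to fail are steps 8, 9 and 7.

Step 8. What may go wrong: proton transfer from the acidic C2–H or enol form of 12 to the diazo carbon, followed by O- or C-benzylation instead of carbonyl addition; sluggish addition to the hindered, electron-rich aryl ketone; or migration of C2 instead of the aryl carbon. The fallback sets out from 12 and 4 and comes back to the route at 14. It keeps the ring expansion but brings ring D in afterwards: 12 would be homologated with TMSCHN2 (BF3·OEt2, CH2Cl2, −78 °C, aryl migration) to 7-(benzyloxy)-4-(trimethylsilyl)-2-[3,4,5-tris(benzyloxy)phenyl]chroman-3-one F1, which is protodesilylated on work-up (1 M HCl, THF) to 7-(benzyloxy)-2-[3,4,5-tris(benzyloxy)phenyl]chroman-3-one F2. Pd-catalysed α-arylation of F2 at the benzylic C4 methylene with the bromide 4 (Pd2(dba)3, tBu3P·HBF4, NaOtBu, toluene, 80 °C) should then give 14.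

Step 9. What may go wrong: insufficient catalyst control over which enantiomeric series of the interconverting ketone is reduced, or slow hydride transfer to the doubly α-branched ketone. The fallback sets out from 14 and comes back at 15. It relies on substrate control only: after equilibration with DBU, reduction with NaBH4 (THF/MeOH, −40 °C) should give the two 2,3-trans-3,4-cis alcohols, 15 and its upper-unit (2S,3R,4S) diastereomer F3. These are diastereomers because of the lower unit and would be separated by chromatography; F3 would be oxidised back to 14 with Dess–Martin periodinane and recycled.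

Step 7. What may go wrong: loss of benzyl ethers or decarbonylation of the activated acyl group under the acidic acylation conditions, or ring closure at the position between the two oxygens. The fallback sets out from 9 and comes back at 12. It closes the furanone ring by an anionic route: Jocic–Reeve reaction of 9 with 2-bromo-5-(benzyloxy)phenol (CHBr3, KOH, LiCl, dioxane/H2O) would give rac-2-[5-(benzyloxy)-2-bromophenoxy]-2-[3,4,5-tris(benzyloxy)phenyl]acetic acid F4, and esterification (MeI, K2CO3, DMF) its methyl ester F5. Bromine–lithium exchange (nBuLi, THF, −100 °C) gives the aryllithium F6, which closes onto the ester (Parham cyclization) to give 12 with the ring position fixed by the bromine.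

Further compounds
F1 | step 8 | 7-(benzyloxy)-4-(trimethylsilyl)-2-[3,4,5-tris(benzyloxy)phenyl]chroman-3-one | O=C1C([Si](C)(C)C)c2ccc(OCc3ccccc3)cc2OC1c1cc(OCc2ccccc2)c(OCc2ccccc2)c(OCc2ccccc2)c1
F2 | step 8 | 7-(benzyloxy)-2-[3,4,5-tris(benzyloxy)phenyl]chroman-3-one | O=C1Cc2ccc(OCc3ccccc3)cc2OC1c1cc(OCc2ccccc2)c(OCc2ccccc2)c(OCc2ccccc2)c1
F3 | step 9 | (2S,3R,4S)-7-(benzyloxy)-2-[3,4,5-tris(benzyloxy)phenyl]-4-{(2R,3R)-3,5,7-tris(benzyloxy)-2-[3,4,5-tris(benzyloxy)phenyl]chroman-8-yl}chroman-3-ol | c1ccccc1COc1ccc2c(c1)O[C@@H](c1cc(OCc3ccccc3)c(OCc3ccccc3)c(OCc3ccccc3)c1)[C@H](O)[C@@H]2c1c(OCc3ccccc3)cc(OCc3ccccc3)c2c1O[C@H](c1cc(OCc3ccccc3)c(OCc3ccccc3)c(OCc3ccccc3)c1)[C@H](OCc1ccccc1)C2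
F4 | step 7 | rac-2-[5-(benzyloxy)-2-bromophenoxy]-2-[3,4,5-tris(benzyloxy)phenyl]acetic acid | OC(=O)C(Oc1cc(OCc2ccccc2)ccc1Br)c1cc(OCc2ccccc2)c(OCc2ccccc2)c(OCc2ccccc2)c1
F5 | step 7 | methyl rac-2-[5-(benzyloxy)-2-bromophenoxy]-2-[3,4,5-tris(benzyloxy)phenyl]acetate | COC(=O)C(Oc1cc(OCc2ccccc2)ccc1Br)c1cc(OCc2ccccc2)c(OCc2ccccc2)c(OCc2ccccc2)c1
F6 | step 7 | methyl rac-2-[5-(benzyloxy)-2-lithiophenoxy]-2-[3,4,5-tris(benzyloxy)phenyl]acetate | COC(=O)C(Oc1cc(OCc2ccccc2)ccc1[Li])c1cc(OCc2ccccc2)c(OCc2ccccc2)c(OCc2ccccc2)c1
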